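**Plan**

1. Retrosynthesis: the two aryl O–Si bonds are cut first, then C8–C9 (carbinol carbon to allylic CH2). C8–C9 is cut as an allylboration with allylic transposition, giving trienal 7 (C9–C18) and allylboronate 16 (C1–C8, boron on C6).
2. 16 goes back through C6–B (SN2′ borylation), C7=C8 (cross-metathesis) and C2–C3 (enolate alkylation) to acetophenone 8. 7 goes back through its acetal and C12=C13 (Wittig) to leaf alcohol 1.
3. Enabling feature: the C9 hydroxyl is homoallylic to the Z-alkene C6=C7, so O–C9–C8–C7=C6 is the retron of a six-membered B–O–C9–C8–C7–C6 chair. A boronate on C6 is the only helper and leaves in the same step. No ring is built; the 2,6-dihydroxy-4-methoxyphenyl ring is bought.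
4. Forward: C13–C18 + C9–C12 (steps 1–4); arene-C1–C2 + C3–C7 + C8 (steps 5–9); then C8–C9 (step 10) and desilylation (step 11).
5. Stereochemistry: C9 (R) comes by 1,3-chirality transfer from the C6 boron stereocentre, which a chiral copper catalyst sets in step 9; a matched chiral phosphoric acid reinforces it. 6Z comes from the axial C6 chain in that chair, 12Z from the Wittig reaction; 10E is bought with 4 and 15Z with 1.

Key step: step 10

Remark: the absolute sense of induction of (S,S)-QuinoxP* in step 9 and of (R)-TRIP in step 10 is assumed from the closest analogies; if either runs the other way its antipode is used, the requirement fixed by the chair analysis being the (6R)-boronate and Re-face attack on 7.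

**Step 1**
Reactants: 1 (Z)-hex-3-en-1-ol
Product: 2 (Z)-1-iodohex-3-ene
Conditions: PPh3, I2, imidazole, CH2Cl2, 0 °C to rt
Reagents that add atoms: iodine, II
Why: Appel-type iodination of a primary alcohol proceeds by SN2 displacement of the alkoxyphosphonium ion and should leave the remote Z-alkene untouched.

**Step 2**
Reactants: 2 (Z)-1-iodohex-3-ene
Product: 3 [(Z)-hex-3-en-1-yl]triphenylphosphonium iodide
Conditions: PPh3, MeCN, reflux
Reagents that add atoms: triphenylphosphine, c1ccc(cc1)P(c1ccccc1)c1ccccc1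
Why: SN2 quaternisation of triphenylphosphine by a primary iodide should give the crystalline Wittig salt.

**Step 3**
Reactants: 3 [(Z)-hex-3-en-1-yl]triphenylphosphonium iodide; 4 (E)-4,4-dimethoxybut-2-enal
Product: 6 (2E,4Z,7Z)-1,1-dimethoxydeca-2,4,7-triene, via phosphorus ylide 5 (not isolated)
Conditions: NaN(SiMe3)2, THF, −78 °C; then 4, −78 °C to rt
Reagents that add atoms: none
Why: Wittig olefination of a non-stabilised ylide under lithium-free conditions closes the cis-oxaphosphetane kinetically and should give the new 4Z alkene, while the 2E alkene comes in unchanged with 4 and the acetal masks the future C9.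

**Step 4**
Reactants: 6 (2E,4Z,7Z)-1,1-dimethoxydeca-2,4,7-triene
Product: 7 (2E,4Z,7Z)-deca-2,4,7-trienal
Conditions: aqueous oxalic acid, THF, 0 °C, short contact; used at once
Reagents that add atoms: water, O
Why: acetal hydrolysis of a dienylic acetal is fast through the conjugated oxocarbenium ion, so weak acid at 0 °C should free the aldehyde before the 4Z alkene can equilibrate.

**Step 5**
Reactants: 8 1-(2,6-dihydroxy-4-methoxyphenyl)ethan-1-one; 9 5-bromopent-1-ene
Product: 11 1-(2,6-dihydroxy-4-methoxyphenyl)hept-6-en-1-one, via trilithium enolate bisphenoxide 10 (not isolated)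
Conditions: LiN(i-Pr)2 (3.3 equiv), THF, −78 to 0 °C; then 9, DMPU, Bu4NI (cat.), 0 °C to rt; aq. NH4Cl
Reagents that add atoms: none
Why: enolate alkylation of the polylithiated hydroxyaryl methyl ketone should occur at the terminal enolate carbon, because the two lithium phenoxides are chelated to the enolate oxygen and are far poorer nucleophiles toward a primary halide.

**Step 6**
Reactants: 11 1-(2,6-dihydroxy-4-methoxyphenyl)hept-6-en-1-one
Product: 12 1-[2,6-bis(tert-butyldimethylsilyloxy)-4-methoxyphenyl]hept-6-en-1-one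
Conditions: TBSCl (3 equiv), imidazole, DMAP (cat.), DMF, 40 °C
Reagents that add atoms: tert-butyldimethylsilyl chloride, CC(C)(C)[Si](C)(C)Cl
Why: silylation of both phenols removes the acidic protons before the copper and boron chemistry and gives ethers that fluoride can cleave at the end without acid.

**Step 7**
Reactants: 12 1-[2,6-bis(tert-butyldimethylsilyloxy)-4-methoxyphenyl]hept-6-en-1-one; 13 (Z)-but-2-ene-1,4-diol
Product: 14 (Z)-1-[2,6-bis(tert-butyldimethylsilyloxy)-4-methoxyphenyl]-8-hydroxyoct-6-en-1-one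
Conditions: 13 (3 equiv), Ru(=CH-C6H4-2-O-i-Pr)(SIMes)(S2C6H2Cl2) (5 mol%; S2C6H2Cl2 = 3,6-dichlorobenzene-1,2-dithiolate), THF, 22–40 °C, slight vacuum
Reagents that add atoms: none
Why: stereoretentive olefin cross-metathesis with a ruthenium dithiolate carbene passes through an all-syn metallacyclobutane, so the Z geometry of 13 should be carried into the new C6=C7 allylic alcohol, with the ketone and silyl ethers as spectators.

**Step 8**
Reactants: 14 (Z)-1-[2,6-bis(tert-butyldimethylsilyloxy)-4-methoxyphenyl]-8-hydroxyoct-6-en-1-one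
Product: 15 (Z)-8-[2,6-bis(tert-butyldimethylsilyloxy)-4-methoxyphenyl]-8-oxooct-2-en-1-yl methyl carbonate
Conditions: ClCO2Me, pyridine, CH2Cl2, 0 °C
Reagents that add atoms: methyl chloroformate, COC(=O)Cl
Why: acylation of the primary allylic alcohol with a chloroformate installs the leaving group needed for copper-catalysed allylic substitution.

**Step 9**
Reactants: 15 (Z)-8-[2,6-bis(tert-butyldimethylsilyloxy)-4-methoxyphenyl]-8-oxooct-2-en-1-yl methyl carbonate
Product: 16 (6R)-1-[2,6-bis(tert-butyldimethylsilyloxy)-4-methoxyphenyl]-6-(4,4,5,5-tetramethyl-1,3,2-dioxaborolan-2-yl)oct-7-en-1-one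
Conditions: B2pin2 (1.5 equiv), CuOtBu (5 mol%), (S,S)-QuinoxP* (5 mol%), THF, 0 °C
Reagents that add atoms: bis(pinacolato)diboron, CC1(C)OB(OC1(C)C)B1OC(C)(C)C(C)(C)O1
Why: copper-catalysed enantioselective γ-selective (SN2′) allylic borylation of a (Z)-allylic carbonate (borylcupration of the alkene, then β-elimination of the carbonate) should place boron on C6, the chiral bisphosphine on copper setting that centre as R, while the hindered aryl ketone stays inert.

**Step 10**
Reactants: 16 (6R)-1-[2,6-bis(tert-butyldimethylsilyloxy)-4-methoxyphenyl]-6-(4,4,5,5-tetramethyl-1,3,2-dioxaborolan-2-yl)oct-7-en-1-one; 7 (2E,4Z,7Z)-deca-2,4,7-trienal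
Product: 18 (6Z,9R,10E,12Z,15Z)-1-[2,6-bis(tert-butyldimethylsilyloxy)-4-methoxyphenyl]-9-hydroxyoctadeca-6,10,12,15-tetraen-1-one, via pinacol borate ester 17 (not isolated)
Conditions: 7 (1.3 equiv), (R)-TRIP (10 mol%), 4 Å MS, toluene, −45 to −20 °C; aq. NaHCO3 work-up
Reagents that add atoms: none
Why: This is an allylboration of an aldehyde with an α-substituted, enantioenriched allylboronate, run in its chiral-phosphoric-acid-catalysed, chirality-paired form: the acid hydrogen-bonds a pinacol oxygen and the formyl hydrogen, the aldehyde oxygen binds boron, and C8 attacks C9 through a closed six-membered chair B–O–C9–C8–C7–C6 while the C6–B bond breaks and C6=C7 forms. No ring is closed; the six-membered array exists only in the transition state, and the boron helper leaves C6 in this step and is hydrolysed off oxygen on work-up. C9 is controlled by 1,3-chirality transfer from C6: with the trienyl group equatorial and the C2–C5 chain axial on C6, the (6R)-boronate delivers C8 to the Re face of 7, which gives 9R, and the same axial chain ends up cis to C8, which gives 6Z. The selectivity needed is this chair over the one with the chain equatorial, which would give 6E and 9S; it is secured by the gauche repulsion between an equatorial C6 substituent and the pinacolato oxygens, and by the acid, whose preferred aldehyde face is matched only with the Z-forming chair. Addition should be 1,2 to the aldehyde only, because the closed transition state cannot reach C11 or C13 and the di-ortho-silyloxy aryl ketone is too hindered and electron-rich to bind boron.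

**Step 11**
Reactants: 18 (6Z,9R,10E,12Z,15Z)-1-[2,6-bis(tert-butyldimethylsilyloxy)-4-methoxyphenyl]-9-hydroxyoctadeca-6,10,12,15-tetraen-1-one
Product: 19 (6Z,9R,10E,12Z,15Z)-1-(2,6-dihydroxy-4-methoxyphenyl)-9-hydroxyoctadeca-6,10,12,15-tetraen-1-one
Conditions: Bu4NF/AcOH (1:1, 3 equiv), THF, 0 °C
Reagents that add atoms: none
Why: fluoride-mediated desilylation of the two aryl silyl ethers, buffered with acetic acid, should free the phenols without acid strong enough to ionise the doubly allylic C9 carbinol or base strong enough to move the skipped alkenes.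

**Compound list**

1 | (Z)-hex-3-en-1-ol | CC/C=C\CCO | starting material
2 | (Z)-1-iodohex-3-ene | CC/C=C\CCI | intermediate
3 | [(Z)-hex-3-en-1-yl]triphenylphosphonium iodide | CC/C=C\CC[P+](c1ccccc1)(c1ccccc1)c1ccccc1.[I-] | intermediate
4 | (E)-4,4-dimethoxybut-2-enal | COC(OC)/C=C/C=O | starting material
5 | [(Z)-hex-3-en-1-ylidene]triphenylphosphorane (not isolated) | CC/C=C\CC=P(c1ccccc1)(c1ccccc1)c1ccccc1 | intermediate
6 | (2E,4Z,7Z)-1,1-dimethoxydeca-2,4,7-triene | CC/C=C\C/C=C\C=C\C(OC)OC | intermediate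
7 | (2E,4Z,7Z)-deca-2,4,7-trienal | CC/C=C\C/C=C\C=C\C=O | intermediate
8 | 1-(2,6-dihydroxy-4-methoxyphenyl)ethan-1-one | CC(=O)c1c(O)cc(OC)cc1O | starting material
9 | 5-bromopent-1-ene | C=CCCCBr | starting material
10 | trilithium 1-(4-methoxy-2,6-dioxidophenyl)ethen-1-olate (not isolated) | [Li+].[Li+].[Li+].C=C([O-])c1c([O-])cc(OC)cc1[O-] | intermediate
11 | 1-(2,6-dihydroxy-4-methoxyphenyl)hept-6-en-1-one | C=CCCCCC(=O)c1c(O)cc(OC)cc1O | intermediate
12 | 1-[2,6-bis(tert-butyldimethylsilyloxy)-4-methoxyphenyl]hept-6-en-1-one | C=CCCCCC(=O)c1c(O[Si](C)(C)C(C)(C)C)cc(OC)cc1O[Si](C)(C)C(C)(C)C | intermediate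
13 | (Z)-but-2-ene-1,4-diol | OC/C=C\CO | starting material
14 | (Z)-1-[2,6-bis(tert-butyldimethylsilyloxy)-4-methoxyphenyl]-8-hydroxyoct-6-en-1-one | OC/C=C\CCCCC(=O)c1c(O[Si](C)(C)C(C)(C)C)cc(OC)cc1O[Si](C)(C)C(C)(C)C | intermediate
15 | (Z)-8-[2,6-bis(tert-butyldimethylsilyloxy)-4-methoxyphenyl]-8-oxooct-2-en-1-yl methyl carbonate | COC(=O)OC/C=C\CCCCC(=O)c1c(O[Si](C)(C)C(C)(C)C)cc(OC)cc1O[Si](C)(C)C(C)(C)C | intermediate
16 | (6R)-1-[2,6-bis(tert-butyldimethylsilyloxy)-4-methoxyphenyl]-6-(4,4,5,5-tetramethyl-1,3,2-dioxaborolan-2-yl)oct-7-en-1-one | C=C[C@@H](CCCCC(=O)c1c(O[Si](C)(C)C(C)(C)C)cc(OC)cc1O[Si](C)(C)C(C)(C)C)B1OC(C)(C)C(C)(C)O1 | intermediate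
17 | pinacol borate ester of 18, boron on the C9 oxygen (not isolated) | CC/C=C\C/C=C\C=C\[C@H](OB1OC(C)(C)C(C)(C)O1)C/C=C\CCCCC(=O)c1c(O[Si](C)(C)C(C)(C)C)cc(OC)cc1O[Si](C)(C)C(C)(C)C | intermediate
18 | (6Z,9R,10E,12Z,15Z)-1-[2,6-bis(tert-butyldimethylsilyloxy)-4-methoxyphenyl]-9-hydroxyoctadeca-6,10,12,15-tetraen-1-one | CC/C=C\C/C=C\C=C\[C@H](O)C/C=C\CCCCC(=O)c1c(O[Si](C)(C)C(C)(C)C)cc(OC)cc1O[Si](C)(C)C(C)(C)C | intermediate
19 | (6Z,9R,10E,12Z,15Z)-1-(2,6-dihydroxy-4-methoxyphenyl)-9-hydroxyoctadeca-6,10,12,15-tetraen-1-one | CC/C=C\C/C=C\C=C\[C@H](O)C/C=C\CCCCC(=O)c1c(O)cc(OC)cc1O | target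

**Count**

Total steps: 11. Longest linear sequence: 7 (steps 5–11, from 8).

**Steps most likely to fail**

**Step 10.** Leakage through the chair that carries the C6 chain equatorial would give the 6E alkene with the 9S carbinol, and acid-promoted Z-to-E isomerisation of the 4Z bond of 7 could occur before addition. The fallback takes the alkene geometry out of the bond-forming event: C8–C9 is made by asymmetric propargylation and 6Z by semi-hydrogenation. It sets out from 8 (as 10) and 7 and comes back at 18.
- Commercial 6-chlorohex-2-yn-1-ol is converted with NaI in acetone into 6-iodohex-2-yn-1-ol F1.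
- F1 is added as lithium 6-iodohex-2-yn-1-olate F2 (one further equivalent of LDA) to 10, which should give 1-(2,6-dihydroxy-4-methoxyphenyl)-8-hydroxyoct-6-yn-1-one F3.
- Persilylation (TBSCl, imidazole) should give the tris-silyl ether F4. PPTS in MeOH should then cleave only the primary alkyl silyl ether, giving 1-[2,6-bis(tert-butyldimethylsilyloxy)-4-methoxyphenyl]-8-hydroxyoct-6-yn-1-one F5.
- Methyl chloroformate and pyridine should give the propargylic methyl carbonate F6.
- Copper-catalysed SN2′ borylation (CuOtBu, Xantphos, B2pin2) should give the 1-substituted allenylboronate F7.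
- Chiral-phosphoric-acid-catalysed propargylation of 7 with F7 (the matched enantiomer of TRIP, closed six-membered SE2′ transition state) should give, through borate ester F8, the (9R)-homopropargylic alcohol F9.
- Semi-hydrogenation of F9 (H2, Pd on CaCO3 poisoned with Pb(OAc)2, quinoline, EtOAc) should give 18.

**Step 5.** O-alkylation of a phenoxide, a second alkylation at C2 after proton transfer between product and enolate, or incomplete trianion formation through aggregation may occur. The fallback replaces the unprotected trianion by a protected mono-enolate; it sets out from 8 and 9 and comes back at 11.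
- 8 is converted with MOMCl and i-Pr2NEt into 1-[4-methoxy-2,6-bis(methoxymethoxy)phenyl]ethan-1-one F10.
- LDA in THF at −78 °C should give lithium enolate F11, which is alkylated with 9 (DMPU) to 1-[4-methoxy-2,6-bis(methoxymethoxy)phenyl]hept-6-en-1-one F12.
- HCl in MeOH should remove both acetals and give 11; at this stage the molecule carries only a ketone and an isolated terminal alkene, so acid is harmless.

**Step 7.** The ruthenium dithiolate may decompose through the methylidene generated from the terminal alkene, stalling conversion, or secondary metathesis may erode the Z purity. The fallback gives up Z control at this stage and moves enantiocontrol to a catalyst class that accepts E-substrates; it sets out from 12 and 13 and comes back at 16.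
- 13 and methyl chloroformate (pyridine) should give (Z)-but-2-ene-1,4-diyl dimethyl dicarbonate F13.
- Cross-metathesis of 12 with F13 under the second-generation Hoveyda–Grubbs catalyst RuCl2(SIMes)(=CH-C6H4-2-O-i-Pr) should equilibrate to the (E)-allylic carbonate F14, purified from its minor Z isomer.
- Borylation of F14 with B2pin2 under a chiral sulfonate-bearing N-heterocyclic-carbene copper catalyst (imidazolinium sulfonate, Cu(OTf)2, NaOMe), with the ligand enantiomer chosen for the 6R product, should give 16.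

**Further compounds**

F1 | step 10 | 6-iodohex-2-yn-1-ol | OCC#CCCCI
F2 | step 10 | lithium 6-iodohex-2-yn-1-olate | [Li+].[O-]CC#CCCCI
F3 | step 10 | 1-(2,6-dihydroxy-4-methoxyphenyl)-8-hydroxyoct-6-yn-1-one | OCC#CCCCCC(=O)c1c(O)cc(OC)cc1O
F4 | step 10 | 1-[2,6-bis(tert-butyldimethylsilyloxy)-4-methoxyphenyl]-8-(tert-butyldimethylsilyloxy)oct-6-yn-1-one | CC(C)(C)[Si](C)(C)OCC#CCCCCC(=O)c1c(O[Si](C)(C)C(C)(C)C)cc(OC)cc1O[Si](C)(C)C(C)(C)C
F5 | step 10 | 1-[2,6-bis(tert-butyldimethylsilyloxy)-4-methoxyphenyl]-8-hydroxyoct-6-yn-1-one | OCC#CCCCCC(=O)c1c(O[Si](C)(C)C(C)(C)C)cc(OC)cc1O[Si](C)(C)C(C)(C)C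
F6 | step 10 | 8-[2,6-bis(tert-butyldimethylsilyloxy)-4-methoxyphenyl]-8-oxooct-2-yn-1-yl methyl carbonate | COC(=O)OCC#CCCCCC(=O)c1c(O[Si](C)(C)C(C)(C)C)cc(OC)cc1O[Si](C)(C)C(C)(C)C
F7 | step 10 | 1-[2,6-bis(tert-butyldimethylsilyloxy)-4-methoxyphenyl]-6-(4,4,5,5-tetramethyl-1,3,2-dioxaborolan-2-yl)octa-6,7-dien-1-one | C=C=C(CCCCC(=O)c1c(O[Si](C)(C)C(C)(C)C)cc(OC)cc1O[Si](C)(C)C(C)(C)C)B1OC(C)(C)C(C)(C)O1
F8 | step 10 | pinacol borate ester of F9, boron on the C9 oxygen | CC/C=C\C/C=C\C=C\[C@H](OB1OC(C)(C)C(C)(C)O1)CC#CCCCCC(=O)c1c(O[Si](C)(C)C(C)(C)C)cc(OC)cc1O[Si](C)(C)C(C)(C)C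
F9 | step 10 | (9R,10E,12Z,15Z)-1-[2,6-bis(tert-butyldimethylsilyloxy)-4-methoxyphenyl]-9-hydroxyoctadeca-10,12,15-trien-6-yn-1-one | CC/C=C\C/C=C\C=C\[C@H](O)CC#CCCCCC(=O)c1c(O[Si](C)(C)C(C)(C)C)cc(OC)cc1O[Si](C)(C)C(C)(C)C
F10 | step 5 | 1-[4-methoxy-2,6-bis(methoxymethoxy)phenyl]ethan-1-one | CC(=O)c1c(OCOC)cc(OC)cc1OCOC
F11 | step 5 | lithium 1-[4-methoxy-2,6-bis(methoxymethoxy)phenyl]ethen-1-olate | [Li+].C=C([O-])c1c(OCOC)cc(OC)cc1OCOC
F12 | step 5 | 1-[4-methoxy-2,6-bis(methoxymethoxy)phenyl]hept-6-en-1-one | C=CCCCCC(=O)c1c(OCOC)cc(OC)cc1OCOC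
F13 | step 7 | (Z)-but-2-ene-1,4-diyl dimethyl dicarbonate | COC(=O)OC/C=C\COC(=O)OC
F14 | step 7 | (E)-8-[2,6-bis(tert-butyldimethylsilyloxy)-4-methoxyphenyl]-8-oxooct-2-en-1-yl methyl carbonate | COC(=O)OC/C=C/CCCCC(=O)c1c(O[Si](C)(C)C(C)(C)C)cc(OC)cc1O[Si](C)(C)C(C)(C)C
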